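The runs are simulated for substances that don't exist; scatter was added.

The question is what part of D has reacted after 3.0 h in the violet flask, and what its pH is then.

| flask | D | J | X | remark | time |
|---|---|---|---|---|---|
| violet | 28 mM | 0.084 mM | 2.8 mM | the very flask that is asked about, followed so far |  |
| amber | 19 mM | 0.084 mM | 2.8 mM | run made earlier |  |
| flask | 28 mM | 0.0840 mM | 2.80 mM |  | 3.0 h |

| run | time / min | D / % | G / % |
|---|---|---|---|
| violet | 2.50 | 95 | 1 |
| violet | 8.00 | 81 | 7 |
| violet | 12.0 | 74 | 9 |
| violet | 20.0 | 62 | 16 |
| violet | 30.0 | 51 | 22 |
| violet | 40.0 | 38 | 27 |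
| amber | 5.00 | 89 | 5 |
| amber | 15.0 | 72 | 12 |
| amber | 25.0 | 54 | 20 |
| amber | 40.0 | 41 | 31 |
| amber | 60.0 | 26 | 35 |
| amber | 80.0 | 20 | 39 |

(each reading ± 2 percentage points)

- J is the free proton; pH is minus the decimal logarithm of its molar concentration
- for Z the Q are counted in
- reactions considered so far: D + Z <-> Q; Z <-> L + J; D + X -> E; D + J -> Z + J + G; D -> Z + G
- what has gone from D into another species counts as reacted, even if it can come back

1. part of the D that has reacted at 3.0 h
2. pH of the solution at 3.0 h

D bound into Q counts as reacted, so the D column answers the first question, and I count half-lives in it as you would count time constants. In violet, from first to last reading, D halves every 28.4 min. In amber, from its first reading to the one at 40.0 min, it halves every 31.3 min. Both are readings, and with a scatter of 2 percentage points they lie close despite the different charges of D, which looks pseudo-first-order.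

Amber's later rows differ. From 40.0 min to 80.0 min, the late half-life of D, the time D takes to halve once the run is well advanced, reads 38.6 min, longer than amber's early value. So I use this one for what remains of violet. After its last reading, 38% of D is left, and the remaining time holds 3.62 late half-lives. That leaves 3.08%, so I reckon 96.9% reacted. The readings hold no pH, so I offer none.

The forecast says 91% (85% to 96%) and pH 3.3 (2.7 to 3.9), noting: “Its Ka is not determined by the data.” My figure lies above its range.

The flask gives 94.0% reacted and pH 4.08, and the pH already stood at 4.08 at 3.00 × 10⁻⁴ h.

    D + Z ⇌ Q, settled at all times (K = 1600 /M)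
    Z ⇌ L + J, settled at all times (K = 1.60 × 10⁻¹⁰ M)
    D + X → E (k = 0.0251 /M/s)
    D + J → Z + J + G (k = 1.62 /M/s)
    D → Z + G (k = 3.72 × 10⁻⁵ /s)

In 3.0 h, my late half-life counts 4.66 halvings, but the 5.99% of D left in this flask makes 4.06, fewer. The neighbour flask charged with 48 mM of D ends at 5.36% of D, which again makes fewer than my count, 4.22 halvings.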